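**Plan**

- Retrosynthesis first re-closes the target: the carboxyl carbon on arene carbon C1 lies five bonds from the acetoxy oxygen on C2' of the tridecyl chain (O–C2'–C1'–C2–C1–CO), so acid and carbinol map onto the six-membered lactone ring of a (3R)-3-undecylisochroman-1-one.
- That lactone is cut at two bonds at once, aryl C1–C(=O) and acyl C–O, leaving CO and a symmetric 3,5-bis(benzyloxy)phenyl carbinol whose two ortho C–H bonds are identical.
- The carbinol is cut at the aryl–C1' bond into an aryl Grignard reagent and (R)-1,2-epoxytridecane.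
- Forward: the chain is joined to the arene by epoxide opening, then the only new ring (the lactone) is closed by hydroxyl-directed C–H carbonylation. The peri carbonyl then tells the two ethers apart (8-O-debenzylation, methylation) before the lactone is opened, esterified, acetylated and debenzylated.
- The single stereocenter (R) comes from hydrolytic kinetic resolution of racemic 1,2-epoxytridecane; its C–O bond is never broken afterwards.

Key step: step 5

Remark on the chemistry: the (R,R) enantiomer of (salen)Co(OAc) (salen = dianion of N,N'-bis(3,5-di-tert-butylsalicylidene)-1,2-cyclohexanediamine, trivalent cobalt) is taken to hydrolyse the (S) enantiomer of an unbranched 2-alkyloxirane faster, as is usual for this catalyst class.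

**Route**

Step 1
Reactants: 1 5-bromoresorcinol; 2 benzyl bromide
Product: 3 1,3-bis(benzyloxy)-5-bromobenzene
Conditions: BnBr (2.2 equiv), K2CO3 (3 equiv), DMF, rt to 60 °C
Reagents that add atoms: benzyl bromide (the second equivalent of 2), BrCc1ccccc1
Why: Twofold Williamson ether synthesis, in which each of the two phenoxides is alkylated by one molecule of the reactive benzylic bromide under mild carbonate conditions while the aryl bromide stays inert.

Step 2
Reactants: 4 1-tridecene
Product: 5 rac-1,2-epoxytridecane (2-undecyloxirane)
Conditions: mCPBA (1.2 equiv), CH2Cl2, 0 °C to rt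
Reagents that add atoms: 3-chloroperoxybenzoic acid (mCPBA), OOC(=O)c1cccc(Cl)c1
Why: Prilezhaev epoxidation of a terminal alkene by a peracid is general and should give the racemic monosubstituted oxirane needed for the resolution.

Step 3
Reactants: 5 rac-1,2-epoxytridecane
Product: 6 (R)-1,2-epoxytridecane [(2R)-2-undecyloxirane]
Conditions: (R,R)-(salen)Co(OAc) (0.5 mol %, trivalent cobalt, salen as defined above), H2O (0.55 equiv), THF (minimal), 0 °C to rt; separation from the diol by distillation or silica filtration
Reagents that add atoms: none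
Why: Jacobsen hydrolytic kinetic resolution, in which the chiral cobalt complex activates epoxide and water together and should hydrolyse the (S)-epoxide much faster, leaving the (R)-epoxide that becomes C2' of the target.

Step 4
Reactants: 3 1,3-bis(benzyloxy)-5-bromobenzene; 6 (R)-1,2-epoxytridecane
Product: 8 (2R)-1-[3,5-bis(benzyloxy)phenyl]tridecan-2-ol, via 3,5-bis(benzyloxy)phenylmagnesium bromide 7 (not isolated)
Conditions: Mg, I2 (cat.), THF, reflux; then CuI (10 mol %), 6, THF, −30 to 0 °C; aq NH4Cl
Reagents that add atoms: magnesium, [Mg] (held only in intermediate 7; no reagent atom other than hydrogen ends in 8)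
Why: Copper-catalysed Grignard opening of a terminal epoxide, in which the arylcopper species formed from 7 and CuI attacks the unsubstituted oxirane carbon in an SN2 fashion, so the aryl–CH2 bond forms without touching the carbinol carbon and the R configuration of 6 is carried over.

Step 5
Reactants: 8 (2R)-1-[3,5-bis(benzyloxy)phenyl]tridecan-2-ol; 9 carbon monoxide
Product: 10 (3R)-6,8-bis(benzyloxy)-3-undecylisochroman-1-one
Conditions: Pd(OAc)2 (10 mol %), (+)-menthyl-O2C-Leu-OH [N-(menthyloxycarbonyl)-L-leucine] (20 mol %), AgOAc (3 equiv), Li2CO3 (1 equiv), CO (1 atm), CH2Cl2, 110 °C, sealed vessel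
Reagents that add atoms: none
Why: The reaction is a hydroxyl-directed C–H carbonylation: the carbinol oxygen of 8 binds divalent palladium, acetate-assisted concerted metalation–deprotonation of an ortho C–H bond gives a six-membered palladacycle, CO inserts into the aryl–palladium bond, and acyl–oxygen reductive elimination releases the lactone and zerovalent palladium, which AgOAc returns to divalent palladium. The closest known reaction type is the Pd(OAc)2-catalysed, amino-acid-ligand-enabled carbonylation of phenethyl alcohols to isochroman-1-ones, of which this is a direct application to a secondary, electron-rich member. The single ring closed is the six-membered lactone, and it closes by C–O reductive elimination from a seven-membered acyl palladium alkoxide, formally a 6-exo-trig capture of the acyl carbon by the tethered oxygen. No stereocenter is created; C3 keeps the R configuration of 8 because neither its C–O nor its C–H bond is broken in the productive cycle. Site selectivity is not in question, since the two ortho C–H bonds of the 3,5-bis(benzyloxy)phenyl ring are equivalent, each is activated by a para benzyloxy group, and the position between the two ethers cannot be reached from the tether. The selectivity that must be won is chemoselectivity against β-hydride elimination of the palladium alkoxide to the ketone, and it is secured by the mono-N-protected amino acid ligand, which accelerates C–H cleavage relative to alcohol oxidation.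

Step 6
Reactants: 10 (3R)-6,8-bis(benzyloxy)-3-undecylisochroman-1-one
Product: 11 (3R)-6-(benzyloxy)-8-hydroxy-3-undecylisochroman-1-one
Conditions: BCl3 (1.2 equiv), CH2Cl2, −78 °C; then H2O
Reagents that add atoms: none
Why: Chelation-controlled Lewis acid ether cleavage, in which BCl3 binds between the lactone carbonyl oxygen and the peri 8-ether oxygen so that chloride removes only that benzyl group at low temperature and the remote 6-benzyl ether and the lactone should stay intact.

Step 7
Reactants: 11 (3R)-6-(benzyloxy)-8-hydroxy-3-undecylisochroman-1-one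
Product: 12 (3R)-6-(benzyloxy)-8-methoxy-3-undecylisochroman-1-one
Conditions: MeI (3 equiv), K2CO3 (2 equiv), DMF, 50 °C
Reagents that add atoms: iodomethane, CI
Why: Williamson O-methylation of the hydrogen-bonded 8-phenol with carbonate and iodomethane in a dipolar solvent is routine for 8-hydroxyisochromanones and cannot affect C3, which carries no acidic hydrogen.

Step 8
Reactants: 12 (3R)-6-(benzyloxy)-8-methoxy-3-undecylisochroman-1-one; 2 benzyl bromide
Product: 14 benzyl 4-(benzyloxy)-2-[(2R)-2-hydroxytridecyl]-6-methoxybenzoate, via potassium hydroxy carboxylate 13 (not isolated)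
Conditions: KOH (1.1 equiv), EtOH–H2O, 70 °C; evaporation to dryness (toluene azeotrope); BnBr (1.5 equiv), DMF, rt
Reagents that add atoms: potassium hydroxide, [K+].[OH-] (its oxygen becomes a carboxyl oxygen; potassium is held only in 13)
Why: Saponification followed by SN2 O-alkylation of the carboxylate, in which hydroxide opens the lactone and the dry potassium salt is benzylated on oxygen in DMF while the neutral secondary alcohol does not react and the two ortho substituents slow re-lactonisation of the ester.

Step 9
Reactants: 14 benzyl 4-(benzyloxy)-2-[(2R)-2-hydroxytridecyl]-6-methoxybenzoate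
Product: 15 benzyl 2-[(2R)-2-acetoxytridecyl]-4-(benzyloxy)-6-methoxybenzoate
Conditions: Ac2O, pyridine, DMAP (cat.), CH2Cl2, 0 °C to rt (on crude 14)
Reagents that add atoms: acetic anhydride, CC(=O)OC(C)=O
Why: DMAP-catalysed acetylation of the secondary alcohol with acetic anhydride is fast, leaves the C–O bond and hence the R configuration untouched, and blocks the hydroxyl before it can re-close the lactone.

Step 10
Reactants: 15 benzyl 2-[(2R)-2-acetoxytridecyl]-4-(benzyloxy)-6-methoxybenzoate
Product: 16 2-[(2R)-2-acetoxytridecyl]-4-hydroxy-6-methoxybenzoic acid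
Conditions: H2 (1 atm), Pd/C (10 wt % Pd), EtOAc, rt
Reagents that add atoms: none
Why: Catalytic hydrogenolysis over palladium on carbon should cleave the benzyl ester and the benzyl aryl ether in one operation, while the homobenzylic acetate, the methyl ether and the stereocenter are inert in a neutral aprotic solvent.

**Compound list**

1 | 5-bromoresorcinol (5-bromobenzene-1,3-diol) | Oc1cc(O)cc(Br)c1 | starting material
2 | benzyl bromide | BrCc1ccccc1 | starting material
3 | 1,3-bis(benzyloxy)-5-bromobenzene | Brc1cc(OCc2ccccc2)cc(OCc2ccccc2)c1 | intermediate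
4 | 1-tridecene | C=CCCCCCCCCCCC | starting material
5 | rac-1,2-epoxytridecane (2-undecyloxirane) | CCCCCCCCCCCC1CO1 | intermediate
6 | (R)-1,2-epoxytridecane [(2R)-2-undecyloxirane] | CCCCCCCCCCC[C@@H]1CO1 | intermediate
7 | 3,5-bis(benzyloxy)phenylmagnesium bromide | Br[Mg]c1cc(OCc2ccccc2)cc(OCc2ccccc2)c1 | intermediate (not isolated)
8 | (2R)-1-[3,5-bis(benzyloxy)phenyl]tridecan-2-ol | CCCCCCCCCCC[C@H](Cc1cc(OCc2ccccc2)cc(OCc2ccccc2)c1)O | intermediate
9 | carbon monoxide | [C-]#[O+] | starting material
10 | (3R)-6,8-bis(benzyloxy)-3-undecylisochroman-1-one | CCCCCCCCCCC[C@H]1OC(=O)c2c(OCc3ccccc3)cc(OCc3ccccc3)cc2C1 | intermediate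
11 | (3R)-6-(benzyloxy)-8-hydroxy-3-undecylisochroman-1-one | CCCCCCCCCCC[C@H]1OC(=O)c2c(O)cc(OCc3ccccc3)cc2C1 | intermediate
12 | (3R)-6-(benzyloxy)-8-methoxy-3-undecylisochroman-1-one | CCCCCCCCCCC[C@H]1OC(=O)c2c(OC)cc(OCc3ccccc3)cc2C1 | intermediate
13 | potassium 4-(benzyloxy)-2-[(2R)-2-hydroxytridecyl]-6-methoxybenzoate | CCCCCCCCCCC[C@H](Cc1cc(OCc2ccccc2)cc(OC)c1C(=O)[O-])O.[K+] | intermediate (not isolated)
14 | benzyl 4-(benzyloxy)-2-[(2R)-2-hydroxytridecyl]-6-methoxybenzoate | CCCCCCCCCCC[C@H](Cc1cc(OCc2ccccc2)cc(OC)c1C(=O)OCc1ccccc1)O | intermediate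
15 | benzyl 2-[(2R)-2-acetoxytridecyl]-4-(benzyloxy)-6-methoxybenzoate | CCCCCCCCCCC[C@H](Cc1cc(OCc2ccccc2)cc(OC)c1C(=O)OCc1ccccc1)OC(C)=O | intermediate
16 | 2-[(2R)-2-acetoxytridecyl]-4-hydroxy-6-methoxybenzoic acid | CCCCCCCCCCC[C@H](Cc1cc(O)cc(OC)c1C(=O)O)OC(C)=O | target

**Step count**

Total: 10 steps. Longest linear sequence: 9 steps (steps 2 to 10, from 1-tridecene); the arene branch adds step 1 before the convergence in step 4.

**Steps most likely to fail**

Step 5 (directed C–H carbonylation). The secondary palladium alkoxide may undergo β-hydride elimination to the ketone, CO may reduce the catalyst to palladium black before turnover, and palladation at an ortho carbon flanked by a benzyloxy group may be slow. The fallback sets out from 8 and comes back at 10; it replaces C–H activation by a halide handle. Electrophilic bromination with NBS in MeCN at 0 °C should go ortho to the side chain and para to a benzyloxy group, giving (2R)-1-[3,5-bis(benzyloxy)-2-bromophenyl]tridecan-2-ol F1. Carbonylative lactonisation of this bromo alcohol (Pd(OAc)2, Xantphos, K2CO3, CO 1 atm, toluene, 100 °C) proceeds by oxidative addition of the C–Br bond to zerovalent palladium, CO insertion and capture of the acyl group by the tethered hydroxyl, and should deliver 10.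

Step 8 (lactone opening and benzylation). The hydroxy ester may re-close to the lactone with loss of benzyl alcohol before it is acetylated, or the carboxylate may alkylate incompletely. The fallback sets out from 12 and comes back at 16; it takes the carbonyl out of play by reduction and restores it at the end. LiAlH4 in THF at 0 °C should reduce 12 to (2R)-1-[5-(benzyloxy)-2-(hydroxymethyl)-3-methoxyphenyl]tridecan-2-ol F2. TBSCl and imidazole in CH2Cl2 should silylate the primary benzylic hydroxyl selectively to give (2R)-1-[5-(benzyloxy)-2-{[tert-butyl(dimethyl)silyl]oxymethyl}-3-methoxyphenyl]tridecan-2-ol F3. Ac2O, pyridine and DMAP should then give (2R)-1-[5-(benzyloxy)-2-{[tert-butyl(dimethyl)silyl]oxymethyl}-3-methoxyphenyl]tridecan-2-yl acetate F4. HF·pyridine in THF removes the silyl group to give (2R)-1-[5-(benzyloxy)-2-(hydroxymethyl)-3-methoxyphenyl]tridecan-2-yl acetate F5. Dess–Martin periodinane in CH2Cl2 gives (2R)-1-[5-(benzyloxy)-2-formyl-3-methoxyphenyl]tridecan-2-yl acetate F6. Pinnick oxidation (NaClO2, NaH2PO4, 2-methyl-2-butene, t-BuOH–H2O) gives 2-[(2R)-2-acetoxytridecyl]-4-(benzyloxy)-6-methoxybenzoic acid F7. Hydrogenolysis of the remaining benzyl ether (H2, Pd/C, EtOAc) then gives 16.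

Step 6 (mono-debenzylation). Discrimination between the chelated and the remote benzyl ether may be incomplete, with loss of both groups or partial opening of the lactone by the Lewis acid. The fallback sets out from 10 and comes back at 11; it removes both ethers and reinstalls one by exploiting phenol reactivity instead of ether reactivity. Hydrogenolysis (H2, Pd/C, EtOAc) should give (3R)-6,8-dihydroxy-3-undecylisochroman-1-one F8. Benzylation with benzyl bromide 2 (1 equiv) and K2CO3 in acetone at rt should then take the free 6-hydroxyl and spare the 8-hydroxyl that is hydrogen-bonded to the lactone carbonyl, giving 11.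

**Further compounds**

F1 | step 5 | (2R)-1-[3,5-bis(benzyloxy)-2-bromophenyl]tridecan-2-ol | CCCCCCCCCCC[C@H](Cc1cc(OCc2ccccc2)cc(OCc2ccccc2)c1Br)O
F2 | step 8 | (2R)-1-[5-(benzyloxy)-2-(hydroxymethyl)-3-methoxyphenyl]tridecan-2-ol | CCCCCCCCCCC[C@H](Cc1cc(OCc2ccccc2)cc(OC)c1CO)O
F3 | step 8 | (2R)-1-[5-(benzyloxy)-2-{[tert-butyl(dimethyl)silyl]oxymethyl}-3-methoxyphenyl]tridecan-2-ol | CCCCCCCCCCC[C@H](Cc1cc(OCc2ccccc2)cc(OC)c1CO[Si](C)(C)C(C)(C)C)O
F4 | step 8 | (2R)-1-[5-(benzyloxy)-2-{[tert-butyl(dimethyl)silyl]oxymethyl}-3-methoxyphenyl]tridecan-2-yl acetate | CCCCCCCCCCC[C@H](Cc1cc(OCc2ccccc2)cc(OC)c1CO[Si](C)(C)C(C)(C)C)OC(C)=O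
F5 | step 8 | (2R)-1-[5-(benzyloxy)-2-(hydroxymethyl)-3-methoxyphenyl]tridecan-2-yl acetate | CCCCCCCCCCC[C@H](Cc1cc(OCc2ccccc2)cc(OC)c1CO)OC(C)=O
F6 | step 8 | (2R)-1-[5-(benzyloxy)-2-formyl-3-methoxyphenyl]tridecan-2-yl acetate | CCCCCCCCCCC[C@H](Cc1cc(OCc2ccccc2)cc(OC)c1C=O)OC(C)=O
F7 | step 8 | 2-[(2R)-2-acetoxytridecyl]-4-(benzyloxy)-6-methoxybenzoic acid | CCCCCCCCCCC[C@H](Cc1cc(OCc2ccccc2)cc(OC)c1C(=O)O)OC(C)=O
F8 | step 6 | (3R)-6,8-dihydroxy-3-undecylisochroman-1-one | CCCCCCCCCCC[C@H]1OC(=O)c2c(O)cc(O)cc2C1
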